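Ring A (N1, C2, C3, C4, C4a, C8a) is disconnected at C3, the carbon between the methyl-bearing C2 and the C4 carbonyl. Removing it leaves an N-methoxy 3-oxypyrrole fused to ring B. In the forward sense, dibromocarbene inserts this carbon into the pyrrole bond between the methyl-bearing and the silyloxy-bearing carbon. One operation forms C2–C3 and C3–C4, unveils the C4 carbonyl and leaves bromine on C3 for a final methoxylation. The precursor is the 4,7-cis 1,7-dimethoxy-2-methyl-3-silyloxy-4-(5-phenylpentyl)tetrahydroindole. Its two ring B stereocentres, C–OMe from a chiral alcohol and C–alkyl from a catalyst-controlled conjugate addition, are set before any heterocycle exists.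

Key step: step 9

Remark: the target is the (5S,8R), 5,8-cis isomer; (1R,2R)-2-methoxycyclohexan-1-ol and tert-butyl N-methoxycarbamate are taken as purchasable, and the alanine-type side-chain centre is used racemic because it becomes sp2 in the pyrrole.

Step 1
Reactants: 1 (1R,2R)-2-methoxycyclohexan-1-ol
Product: 2 (R)-2-methoxycyclohexan-1-one
Conditions: TEMPO (10 mol %), PhI(OAc)2, CH2Cl2, rt
Reagents that add atoms: none
Why: TEMPO-catalysed oxidation of a secondary alcohol (oxoammonium mechanism) runs under near-neutral conditions, so the methoxy-bearing carbon, taken from the chiral starting material and destined to become C8, should not enolise.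

Step 2
Reactants: 2 (R)-2-methoxycyclohexan-1-one
Product: 4 (R)-6-methoxycyclohex-2-en-1-one, via lithium enolate 3 (not isolated)
Conditions: LiN(i-Pr)2, THF, −78 °C; then PhS(Cl)=N-t-Bu, −78 °C
Reagents that add atoms: none
Why: Kinetic deprotonation of an α-alkoxy ketone occurs at the CH2 remote from the alkoxy group, and the enolate is dehydrogenated in one pot by the sulfinimidoyl chloride (S-attack, then syn-elimination), so the methoxy stereocentre is never deprotonated.

Step 3
Reactants: 5 tert-butyl N-methoxycarbamate; 6 methyl 2-bromopropanoate (racemic)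
Product: 7 methyl 2-[(tert-butoxycarbonyl)(methoxy)amino]propanoate (racemic)
Conditions: K2CO3, DMF, rt → 40 °C
Reagents that add atoms: none
Why: SN2 N-alkylation of the acidic N-alkoxycarbamate by an α-bromo ester fixes the N-methoxy nitrogen on the future C2 before any ketone is present, which removes the regiochemical ambiguity of a later methoxyamine condensation on a diketone.

Step 4
Reactants: 7 methyl 2-[(tert-butoxycarbonyl)(methoxy)amino]propanoate (racemic)
Product: 8 tert-butyl N-methoxy-N-(1-oxopropan-2-yl)carbamate (racemic)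
Conditions: i-Bu2AlH, CH2Cl2, −78 °C
Reagents that add atoms: none
Why: Partial reduction of an N-protected α-amino ester at low temperature stops at the aldehyde because the tetrahedral aluminate collapses only on work-up.

Step 5
Reactants: 4 (R)-6-methoxycyclohex-2-en-1-one; 8 tert-butyl N-methoxy-N-(1-oxopropan-2-yl)carbamate (racemic); 9 (5-bromopentyl)benzene
Product: 13 (3S,6R)-2-{2-[(tert-butoxycarbonyl)(methoxy)amino]-1-hydroxypropyl}-6-methoxy-3-(5-phenylpentyl)cyclohexan-1-one (mixed epimers at C2 plus both side-chain carbons), via Grignard reagent 10 (not isolated), via dialkylzinc 11 (not isolated), via zinc enolate 12 (not isolated)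
Conditions: 9, Mg, Et2O; ZnCl2 (0.5 equiv), then 1,4-dioxane, filtration; 4, Cu(OTf)2 (2 mol %), (S,R,R)-configured BINOL-derived phosphoramidite [O,O'-(S)-1,1'-binaphthyl-2,2'-diyl N,N-bis((R)-1-phenylethyl)phosphoramidite] (4 mol %), toluene, −30 °C; then 8, −30 → 0 °C
Reagents that add atoms: none
Why: Copper-catalysed asymmetric conjugate addition of the dialkylzinc, with the ligand enantiomer that gives the (S)-3-alkylcyclohexanone series from cyclohex-2-enone, should deliver the chain to C3 on the face cis to the C6 methoxy group under catalyst control (the face also expected for axial attack on the half-chair with a pseudo-equatorial methoxy group), setting the future C5 as S, and the regiodefined zinc enolate is trapped in a tandem aldol reaction so that the new C–C bond forms only at C2.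

Step 6
Reactants: 13 (3S,6R)-2-{2-[(tert-butoxycarbonyl)(methoxy)amino]-1-hydroxypropyl}-6-methoxy-3-(5-phenylpentyl)cyclohexan-1-one
Product: 14 (3S,6R)-2-{2-[(tert-butoxycarbonyl)(methoxy)amino]propanoyl}-6-methoxy-3-(5-phenylpentyl)cyclohexan-1-one (enolised 1,3-diketone; side-chain epimers)
Conditions: Dess–Martin periodinane (1.2 equiv), CH2Cl2, 0 °C → rt
Reagents that add atoms: none
Why: Dess–Martin oxidation of a β-hydroxy ketone to the 1,3-diketone is non-basic, so the Boc group, the N–O bond and the α-methoxy stereocentre should survive while the carbinol and ring C2 centres are erased.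

Step 7
Reactants: 14 (3S,6R)-2-{2-[(tert-butoxycarbonyl)(methoxy)amino]propanoyl}-6-methoxy-3-(5-phenylpentyl)cyclohexan-1-one
Product: 16 (4S,7R)-1,7-dimethoxy-2-methyl-4-(5-phenylpentyl)-1,2,4,5,6,7-hexahydro-3H-indol-3-one (C2 epimers), via amino diketone 15 (not isolated)
Conditions: CF3CO2H, CH2Cl2, 0 °C; concentrate; EtOH, 40 °C
Reagents that add atoms: none
Why: Acidolysis of the Boc group frees the N-methoxyamine, whose only possible cyclocondensation is with the ring ketone (five-membered enaminone formation from an amine and a 1,3-diketone), and the iminium formed loses the proton between the two carbonyl carbons, not the one on the methoxy-bearing carbon.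

Step 8
Reactants: 16 (4S,7R)-1,7-dimethoxy-2-methyl-4-(5-phenylpentyl)-1,2,4,5,6,7-hexahydro-3H-indol-3-one
Product: 17 (4S,7R)-3-[(tert-butyldimethylsilyl)oxy]-1,7-dimethoxy-2-methyl-4-(5-phenylpentyl)-4,5,6,7-tetrahydro-1H-indole
Conditions: TBSOTf, Et3N, CH2Cl2, −78 → 0 °C
Reagents that add atoms: tert-butyldimethylsilyl trifluoromethanesulfonate, CC(C)(C)[Si](C)(C)OS(=O)(=O)C(F)(F)F
Why: O-Silylation of the vinylogous amide oxygen followed by loss of the C2 proton (soft enolisation) aromatises the ring to the 3-silyloxypyrrole, both C2 epimers converging to one compound, and the bulky silyl ether is chosen to withstand alkoxide at low temperature.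

Step 9
Reactants: 17 (4S,7R)-3-[(tert-butyldimethylsilyl)oxy]-1,7-dimethoxy-2-methyl-4-(5-phenylpentyl)-4,5,6,7-tetrahydro-1H-indole; 18 bromoform
Product: 21 (5S,8R)-3-bromo-1,8-dimethoxy-2-methyl-5-(5-phenylpentyl)-5,6,7,8-tetrahydroquinolin-4(1H)-one, via dibromocyclopropane 19 (not isolated), via pyridinium bromide 20 (not isolated)
Conditions: KOt-Bu (added in portions), pentane, −20 °C → rt
Reagents that add atoms: none
Why: Proposed new method: dibromocarbene, formed by α-elimination from bromoform, should add as an electrophile to the most electron-rich π bond of the pyrrole, the C2–C3 bond that is at once an enamine and a silyl enol ether, and the gem-dibromocyclopropane should open in a cyclopropyl-to-allyl fashion with loss of bromide, pushed by the ring nitrogen and the silyloxy oxygen, to a 3-bromo-4-silyloxypyridinium ion that gives up its silyl group to bromide or alkoxide. The closest known reaction types are the Ciamician–Dennstedt conversion of pyrroles and indoles into 3-halopyridines and 3-haloquinolines and the dihalocarbene ring expansion of cyclic silyl enol ethers to α-halo enones; new is their combination on an N-alkoxy 3-silyloxypyrrole, where the oxygen substituent lets a neutral 4-pyridone form although nitrogen is substituted. Ring A is closed by one-carbon ring expansion of the five-membered ring (disrotatory electrocyclic opening of the fused cyclopropane), not by an end-to-end cyclisation. No stereocentre is created, and C4 and C7 of ring B (C5 and C8 of the product) lie outside the reacting π system and are carried through. The step needs site selectivity for the C2–C3 bond over the ring-fusion bond, which the double donor substitution and the open environment of C2–C3 should secure (the fusion bond is flanked by the C4 chain and the C7 methoxy group, and its adduct could open only to a strained bridged cation). It also needs cyclopropanation to outrun simple C-alkylation at C2, which the neutral silyl ether, unlike a free pyrrol-3-olate, should favour.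

Step 10
Reactants: 21 (5S,8R)-3-bromo-1,8-dimethoxy-2-methyl-5-(5-phenylpentyl)-5,6,7,8-tetrahydroquinolin-4(1H)-one
Product: 22 (5S,8R)-1,3,8-trimethoxy-2-methyl-5-(5-phenylpentyl)-5,6,7,8-tetrahydroquinolin-4(1H)-one (waltherione H)
Conditions: CuI (20 mol %), 1,10-phenanthroline (40 mol %), NaOMe, MeOH/DMF, 80 °C
Reagents that add atoms: sodium methoxide, [Na+].[O-]C
Why: Copper-catalysed Ullmann-type C–O coupling should replace the C3 bromide of the pyridone by methoxide without involving the two ring B stereocentres.

Compound list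
1 | (1R,2R)-2-methoxycyclohexan-1-ol | O[C@@H]1CCCC[C@H]1OC | starting material
2 | (R)-2-methoxycyclohexan-1-one | O=C1CCCC[C@H]1OC | intermediate
3 | lithium (R)-6-methoxycyclohex-1-en-1-olate (not isolated) | [Li+].[O-]C1=CCCC[C@H]1OC | intermediate
4 | (R)-6-methoxycyclohex-2-en-1-one | O=C1C=CCC[C@H]1OC | intermediate
5 | tert-butyl N-methoxycarbamate | CONC(=O)OC(C)(C)C | starting material
6 | methyl 2-bromopropanoate (racemic) | COC(=O)C(C)Br | starting material
7 | methyl 2-[(tert-butoxycarbonyl)(methoxy)amino]propanoate (racemic) | COC(=O)C(C)N(OC)C(=O)OC(C)(C)C | intermediate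
8 | tert-butyl N-methoxy-N-(1-oxopropan-2-yl)carbamate (racemic) | O=CC(C)N(OC)C(=O)OC(C)(C)C | intermediate
9 | (5-bromopentyl)benzene | BrCCCCCc1ccccc1 | starting material
10 | (5-phenylpentyl)magnesium bromide (not isolated) | Br[Mg]CCCCCc1ccccc1 | intermediate
11 | bis(5-phenylpentyl)zinc (not isolated) | C(CCCCc1ccccc1)[Zn]CCCCCc1ccccc1 | intermediate
12 | (5-phenylpentyl)zinc (3S,6R)-6-methoxy-3-(5-phenylpentyl)cyclohex-1-en-1-olate (not isolated) | c1ccccc1CCCCC[Zn]OC1=C[C@@H](CCCCCc2ccccc2)CC[C@H]1OC | intermediate
13 | (3S,6R)-2-{2-[(tert-butoxycarbonyl)(methoxy)amino]-1-hydroxypropyl}-6-methoxy-3-(5-phenylpentyl)cyclohexan-1-one, epimer mixture at C2 and the side chain | O=C1C(C(O)C(C)N(OC)C(=O)OC(C)(C)C)[C@@H](CCCCCc2ccccc2)CC[C@H]1OC | intermediate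
14 | (3S,6R)-2-{2-[(tert-butoxycarbonyl)(methoxy)amino]propanoyl}-6-methoxy-3-(5-phenylpentyl)cyclohexan-1-one, side-chain epimers | O=C1C(C(=O)C(C)N(OC)C(=O)OC(C)(C)C)[C@@H](CCCCCc2ccccc2)CC[C@H]1OC | intermediate
15 | (3S,6R)-6-methoxy-2-[2-(methoxyamino)propanoyl]-3-(5-phenylpentyl)cyclohexan-1-one (not isolated) | O=C1C(C(=O)C(C)NOC)[C@@H](CCCCCc2ccccc2)CC[C@H]1OC | intermediate
16 | (4S,7R)-1,7-dimethoxy-2-methyl-4-(5-phenylpentyl)-1,2,4,5,6,7-hexahydro-3H-indol-3-one, C2 epimers | CC1N(OC)C2=C(C1=O)[C@@H](CCCCCc1ccccc1)CC[C@H]2OC | intermediate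
17 | (4S,7R)-3-[(tert-butyldimethylsilyl)oxy]-1,7-dimethoxy-2-methyl-4-(5-phenylpentyl)-4,5,6,7-tetrahydro-1H-indole, 4,7-cis | Cc1n(OC)c2c(c1O[Si](C)(C)C(C)(C)C)[C@@H](CCCCCc1ccccc1)CC[C@H]2OC | intermediate
18 | bromoform | BrC(Br)Br | starting material
19 | gem-dibromocyclopropane adduct of 17 across the pyrrole C2–C3 bond, ring B centres as in 17 (not isolated) | CC12N(OC)C3=C(C1(O[Si](C)(C)C(C)(C)C)C2(Br)Br)[C@@H](CCCCCc1ccccc1)CC[C@H]3OC | intermediate
20 | (5S,8R)-3-bromo-4-[(tert-butyldimethylsilyl)oxy]-1,8-dimethoxy-2-methyl-5-(5-phenylpentyl)-5,6,7,8-tetrahydroquinolin-1-ium bromide (not isolated) | Brc1c(C)[n+](OC)c2c(c1O[Si](C)(C)C(C)(C)C)[C@@H](CCCCCc1ccccc1)CC[C@H]2OC.[Br-] | intermediate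
21 | (5S,8R)-3-bromo-1,8-dimethoxy-2-methyl-5-(5-phenylpentyl)-5,6,7,8-tetrahydroquinolin-4(1H)-one, 5,8-cis | Brc1c(C)n(OC)c2c(c1=O)[C@@H](CCCCCc1ccccc1)CC[C@H]2OC | intermediate
22 | (5S,8R)-1,3,8-trimethoxy-2-methyl-5-(5-phenylpentyl)-5,6,7,8-tetrahydroquinolin-4(1H)-one, waltherione H | COc1c(C)n(OC)c2c(c1=O)[C@@H](CCCCCc1ccccc1)CC[C@H]2OC | target

Total step count: 10. Longest linear sequence: 8 steps (steps 1, 2, 5, 6, 7, 8, 9, 10).

Steps most likely to fail

Step 9. The carbene may alkylate C2 without ring expansion (giving a non-aromatic 2-dibromomethyl pyrrolinone after desilylation), may add across the ring-fusion bond, or the alkoxide may strip the N-methoxy group from the pyridinium intermediate by elimination of formaldehyde. The fallback builds ring A by known cyclocondensation; it sets out from enone 4 and comes back at bromopyridone 21. The copper-catalysed addition of 11 to 4 is run as in step 5 and the zinc enolate 12 is trapped with but-2-ynal to give the propargylic aldol (3S,6R)-2-(1-hydroxybut-2-yn-1-yl)-6-methoxy-3-(5-phenylpentyl)cyclohexan-1-one F1. Dess–Martin oxidation gives the ynone diketone (3S,6R)-2-(but-2-ynoyl)-6-methoxy-3-(5-phenylpentyl)cyclohexan-1-one F2. Methoxyamine hydrochloride and NaOAc in EtOH at 60 °C (aza-Michael addition to the ynone, then cyclodehydration onto the ring ketone) should give the 3-unsubstituted pyridone (5S,8R)-1,8-dimethoxy-2-methyl-5-(5-phenylpentyl)-5,6,7,8-tetrahydroquinolin-4(1H)-one F3. NBS in MeCN at 0 °C then brominates the only free ring A position, C3, to give 21.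

Step 5. The cis selectivity may erode if catalyst control is opposed by the existing methoxy centre (mismatched pairing), the enone may racemise by enolisation before addition, or the branched aldehyde may trap the zinc enolate incompletely. The fallback separates the two events and uses a conjugate addition under stronger catalyst control; it sets out from enone 4 and comes back at aldol 13. Rhodium-catalysed addition of (E)-(5-phenylpent-1-en-1-yl)boronic acid (Hayashi–Miyaura reaction; [Rh(acac)(C2H4)2], (S)-BINAP, dioxane/H2O, 60 °C) should give the alkenyl ketone (2R,5S)-2-methoxy-5-[(E)-5-phenylpent-1-en-1-yl]cyclohexan-1-one F4. Hydrogenation (H2, Pd/C, EtOAc) saturates the chain to (2R,5S)-2-methoxy-5-(5-phenylpentyl)cyclohexan-1-one F5. Kinetic deprotonation with LiN(i-Pr)2 in THF at −78 °C, at the CH2 remote from the methoxy group, and addition of aldehyde 8 give 13.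

Step 10. Hot methoxide may remove the N-methoxy group, may epimerise C8 by vinylogous deprotonation, or the bromide may be lost reductively instead of being substituted. The fallback introduces the oxygen through boron under weakly basic conditions; it sets out from bromopyridone 21 and comes back at target 22. Miyaura borylation (PdCl2(dppf), B2pin2, KOAc, dioxane, 80 °C) gives the boronate (5S,8R)-1,8-dimethoxy-2-methyl-5-(5-phenylpentyl)-3-(4,4,5,5-tetramethyl-1,3,2-dioxaborolan-2-yl)-5,6,7,8-tetrahydroquinolin-4(1H)-one F6. Oxidation with NaBO3·4H2O in THF/H2O at rt gives the 3-hydroxypyridone (5S,8R)-3-hydroxy-1,8-dimethoxy-2-methyl-5-(5-phenylpentyl)-5,6,7,8-tetrahydroquinolin-4(1H)-one F7. O-Methylation with MeI and K2CO3 in acetone at rt gives 22.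

Further compounds
F1 | step 9 | (3S,6R)-2-(1-hydroxybut-2-yn-1-yl)-6-methoxy-3-(5-phenylpentyl)cyclohexan-1-one | O=C1C(C(O)C#CC)[C@@H](CCCCCc2ccccc2)CC[C@H]1OC
F2 | step 9 | (3S,6R)-2-(but-2-ynoyl)-6-methoxy-3-(5-phenylpentyl)cyclohexan-1-one | O=C1C(C(=O)C#CC)[C@@H](CCCCCc2ccccc2)CC[C@H]1OC
F3 | step 9 | (5S,8R)-1,8-dimethoxy-2-methyl-5-(5-phenylpentyl)-5,6,7,8-tetrahydroquinolin-4(1H)-one | c1c(C)n(OC)c2c(c1=O)[C@@H](CCCCCc1ccccc1)CC[C@H]2OC
F4 | step 5 | (2R,5S)-2-methoxy-5-[(E)-5-phenylpent-1-en-1-yl]cyclohexan-1-one | O=C1C[C@@H](/C=C/CCCc2ccccc2)CC[C@H]1OC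
F5 | step 5 | (2R,5S)-2-methoxy-5-(5-phenylpentyl)cyclohexan-1-one | O=C1C[C@@H](CCCCCc2ccccc2)CC[C@H]1OC
F6 | step 10 | (5S,8R)-1,8-dimethoxy-2-methyl-5-(5-phenylpentyl)-3-(4,4,5,5-tetramethyl-1,3,2-dioxaborolan-2-yl)-5,6,7,8-tetrahydroquinolin-4(1H)-one | CC1(C)OB(OC1(C)C)c1c(C)n(OC)c2c(c1=O)[C@@H](CCCCCc1ccccc1)CC[C@H]2OC
F7 | step 10 | (5S,8R)-3-hydroxy-1,8-dimethoxy-2-methyl-5-(5-phenylpentyl)-5,6,7,8-tetrahydroquinolin-4(1H)-one | Oc1c(C)n(OC)c2c(c1=O)[C@@H](CCCCCc1ccccc1)CC[C@H]2OC
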